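**Retrosynthetic overview**
- The target comes from its bis-benzyl ether by hydrogenolysis; the aryl ketone is carried as a 2-aryl-1,3-dithiane until the end.
- The lactone CH2–O carbon is carried as a C5 l-menthyloxy acetal (chiral auxiliary), excised reductively after all C–C bonds are in place.
- The quaternary C3 (OH, benzyl) comes from enolate hydroxylation, then benzylation of the α-hydroxy lactone dianion anti to the C4 substituent.
- Key C–C bond (aroyl carbon to C4): Michael addition of lithiated O-benzylvanillin dithiane to (5R)-5-(l-menthyloxy)-2(5H)-furanone, anti to the menthyloxy group; this sets C4.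
- Ring order: the butyrolactone ring is present from the butenolide (opened and re-closed once when the auxiliary leaves); the dithiane is a temporary ring, made first and removed late.

Assumption: (5R)-5-(l-menthyloxy)-2(5H)-furanone is bought as a catalogue compound (otherwise two steps from furfural and (−)-menthol).

**Route**

Step 1
Reactants: 1 4-(benzyloxy)-3-methoxybenzaldehyde (O-benzylvanillin)
Product: 2 2-[4-(benzyloxy)-3-methoxyphenyl]-1,3-dithiane
Conditions: HS(CH2)3SH (1.1 equiv), BF3·OEt2 (0.2 equiv), CH2Cl2, 0 °C → rt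
Reagents that add atoms: propane-1,3-dithiol, SCCCS
Why: Lewis-acid-catalysed dithioacetalisation of an aromatic aldehyde is high-yielding and turns the aldehyde carbon into an aroyl anion equivalent; no stereocentre is formed.

Step 2
Reactants: 1 4-(benzyloxy)-3-methoxybenzaldehyde
Product: 3 [4-(benzyloxy)-3-methoxyphenyl]methanol
Conditions: NaBH4, MeOH, 0 °C
Reagents that add atoms: none
Why: Borohydride reduction of an aryl aldehyde to the benzylic alcohol is clean and leaves the benzyl ether untouched; no stereocentre.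

Step 3
Reactants: 3 [4-(benzyloxy)-3-methoxyphenyl]methanol
Product: 4 4-(benzyloxy)-3-methoxybenzyl bromide
Conditions: PBr3 (0.4 equiv), Et2O, 0 °C; used crude
Reagents that add atoms: phosphorus tribromide, BrP(Br)Br
Why: Bromination of a benzylic alcohol through its phosphite ester (SN2) is fast at 0 °C, and the reactive electron-rich bromide is used at once without chromatography.

Step 4
Reactants: 2 2-[4-(benzyloxy)-3-methoxyphenyl]-1,3-dithiane; 5 (5R)-5-(l-menthyloxy)-2(5H)-furanone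
Product: 8 (4R,5R)-4-{2-[4-(benzyloxy)-3-methoxyphenyl]-1,3-dithian-2-yl}-5-(l-menthyloxy)dihydrofuran-2(3H)-one, via lithiated dithiane 6 (not isolated), via lithium enolate 7 (not isolated)
Conditions: n-BuLi (1.05 equiv), THF, −78 °C, 1 h; then 5, −78 °C, 2 h; AcOH, −78 °C → rt
Reagents that add atoms: none
Why: Michael addition of the sulfur-stabilised 2-lithio-1,3-dithiane to the butenolide is 1,4-selective and occurs on the face anti to the bulky C5 menthyloxy group, which sets C4 as R (the future aroyl-bearing centre), and the enolate is then simply protonated.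

Step 5
Reactants: 8 (4R,5R)-4-{2-[4-(benzyloxy)-3-methoxyphenyl]-1,3-dithian-2-yl}-5-(l-menthyloxy)dihydrofuran-2(3H)-one
Product: 10 (3R,4R,5R)-4-{2-[4-(benzyloxy)-3-methoxyphenyl]-1,3-dithian-2-yl}-3-hydroxy-5-(l-menthyloxy)dihydrofuran-2(3H)-one, via potassium enolate 9 (not isolated)
Conditions: KN(SiMe3)2 (1.2 equiv), THF, −78 °C, 45 min; 2-(phenylsulfonyl)-3-phenyloxaziridine (1.5 equiv), −78 °C, 30 min; AcOH
Reagents that add atoms: 2-(phenylsulfonyl)-3-phenyloxaziridine, O=S(=O)(c1ccccc1)N1OC1c1ccccc1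
Why: Davis oxidation of the potassium enolate at −78 °C is far faster than sulfide oxidation and delivers oxygen anti to the C4 dithiane (mainly the 3,4-trans alcohol, 3R), a provisional configuration because C3 is made planar again in step 6.

Step 6
Reactants: 10 (3R,4R,5R)-4-{2-[4-(benzyloxy)-3-methoxyphenyl]-1,3-dithian-2-yl}-3-hydroxy-5-(l-menthyloxy)dihydrofuran-2(3H)-one; 4 4-(benzyloxy)-3-methoxybenzyl bromide
Product: 12 (3S,4R,5R)-3-[4-(benzyloxy)-3-methoxybenzyl]-4-{2-[4-(benzyloxy)-3-methoxyphenyl]-1,3-dithian-2-yl}-3-hydroxy-5-(l-menthyloxy)dihydrofuran-2(3H)-one, via dilithium enediolate 11 (not isolated)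
Conditions: LiN(iPr)2 (2.3 equiv), THF, −78 → −30 °C, 1 h; DMPU (4 equiv); 4 (1.4 equiv), −78 → −20 °C; AcOH
Reagents that add atoms: none
Why: C-alkylation of the enediolate dianion of the α-hydroxy lactone by the benzylic bromide can only take place anti to the very bulky C4 dithianyl group, so the benzyl ends trans and the hydroxyl cis to it, which sets the quaternary centre as 3S.

Step 7
Reactants: 12 (3S,4R,5R)-3-[4-(benzyloxy)-3-methoxybenzyl]-4-{2-[4-(benzyloxy)-3-methoxyphenyl]-1,3-dithian-2-yl}-3-hydroxy-5-(l-menthyloxy)dihydrofuran-2(3H)-one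
Product: 15 (3S,4S)-3-[4-(benzyloxy)-3-methoxybenzyl]-4-{2-[4-(benzyloxy)-3-methoxyphenyl]-1,3-dithian-2-yl}-3-hydroxydihydrofuran-2(3H)-one, via aldehyde carboxylate 13 (not isolated), via dihydroxy carboxylate 14 (not isolated)
Conditions: NaBH4 (4 equiv), KOH (2 equiv), EtOH/H2O (4:1), 0 °C → rt; then 2 M HCl to pH 2, rt, 2 h
Reagents that add atoms: potassium hydroxide, [K+].[OH-] (its oxygen enters the carboxylate and can remain as a lactone oxygen after re-closure)
Why: Saponification of the pseudo-ester releases menthol and the aldehyde carboxylate, NaBH4 reduces the aldehyde at once and acid lactonises the γ-hydroxy acid, with no bond to C3 or C4 broken, so both centres are retained (C4 becomes S only through a priority change).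

Step 8
Reactants: 15 (3S,4S)-3-[4-(benzyloxy)-3-methoxybenzyl]-4-{2-[4-(benzyloxy)-3-methoxyphenyl]-1,3-dithian-2-yl}-3-hydroxydihydrofuran-2(3H)-one
Product: 16 (3S,4S)-4-[4-(benzyloxy)-3-methoxybenzoyl]-3-[4-(benzyloxy)-3-methoxybenzyl]-3-hydroxydihydrofuran-2(3H)-one
Conditions: Hg(ClO4)2·3H2O (2.2 equiv), CaCO3 (4 equiv), THF/H2O (5:1), 0 °C → rt, 1 h
Reagents that add atoms: water, O
Why: Thiophilic hydrolysis of the dithioacetal assisted by divalent mercury is fast, and the CaCO3 buffer keeps the new β-hydroxy ketone from epimerising at C4 or undergoing retro-aldol cleavage.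

Step 9
Reactants: 16 (3S,4S)-4-[4-(benzyloxy)-3-methoxybenzoyl]-3-[4-(benzyloxy)-3-methoxybenzyl]-3-hydroxydihydrofuran-2(3H)-one
Product: 17 (3S,4S)-3-hydroxy-4-(4-hydroxy-3-methoxybenzoyl)-3-(4-hydroxy-3-methoxybenzyl)dihydrofuran-2(3H)-one
Conditions: H2 (1 atm), 10% Pd/C, EtOAc/EtOH (1:1), rt, 2–4 h (TLC control)
Reagents that add atoms: none
Why: Hydrogenolysis of the two aryl benzyl ethers over palladium on carbon is much faster than reduction of the electron-rich aryl ketone, and no stereocentre is touched.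

**Compound list**

1 | 4-(benzyloxy)-3-methoxybenzaldehyde | COc1cc(C=O)ccc1OCc1ccccc1 | starting material
2 | 2-[4-(benzyloxy)-3-methoxyphenyl]-1,3-dithiane | COc1cc(C2SCCCS2)ccc1OCc1ccccc1 | intermediate
3 | [4-(benzyloxy)-3-methoxyphenyl]methanol | COc1cc(CO)ccc1OCc1ccccc1 | intermediate
4 | 4-(benzyloxy)-3-methoxybenzyl bromide | COc1cc(CBr)ccc1OCc1ccccc1 | intermediate
5 | (5R)-5-{[(1R,2S,5R)-5-methyl-2-(propan-2-yl)cyclohexyl]oxy}furan-2(5H)-one | O=C1C=C[C@H](O[C@@H]2C[C@H](C)CC[C@H]2C(C)C)O1 | starting material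
6 | 2-lithio-2-[4-(benzyloxy)-3-methoxyphenyl]-1,3-dithiane (not isolated) | COc1cc(C2([Li])SCCCS2)ccc1OCc1ccccc1 | intermediate
7 | lithium enolate of 8 (not isolated) | [Li]OC1=C[C@@H](C2(c3ccc(OCc4ccccc4)c(OC)c3)SCCCS2)[C@H](O[C@@H]2C[C@H](C)CC[C@H]2C(C)C)O1 | intermediate
8 | (4R,5R)-4-{2-[4-(benzyloxy)-3-methoxyphenyl]-1,3-dithian-2-yl}-5-(l-menthyloxy)dihydrofuran-2(3H)-one | O=C1C[C@@H](C2(c3ccc(OCc4ccccc4)c(OC)c3)SCCCS2)[C@H](O[C@@H]2C[C@H](C)CC[C@H]2C(C)C)O1 | intermediate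
9 | potassium enolate of 8 (not isolated) | [K]OC1=C[C@@H](C2(c3ccc(OCc4ccccc4)c(OC)c3)SCCCS2)[C@H](O[C@@H]2C[C@H](C)CC[C@H]2C(C)C)O1 | intermediate
10 | (3R,4R,5R)-4-{2-[4-(benzyloxy)-3-methoxyphenyl]-1,3-dithian-2-yl}-3-hydroxy-5-(l-menthyloxy)dihydrofuran-2(3H)-one (major 3,4-trans isomer) | O=C1[C@H](O)[C@@H](C2(c3ccc(OCc4ccccc4)c(OC)c3)SCCCS2)[C@H](O[C@@H]2C[C@H](C)CC[C@H]2C(C)C)O1 | intermediate
11 | dilithium enediolate of 10 (not isolated) | [Li]OC1=C(O[Li])[C@@H](C2(c3ccc(OCc4ccccc4)c(OC)c3)SCCCS2)[C@H](O[C@@H]2C[C@H](C)CC[C@H]2C(C)C)O1 | intermediate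
12 | (3S,4R,5R)-3-[4-(benzyloxy)-3-methoxybenzyl]-4-{2-[4-(benzyloxy)-3-methoxyphenyl]-1,3-dithian-2-yl}-3-hydroxy-5-(l-menthyloxy)dihydrofuran-2(3H)-one | O=C1[C@](O)(Cc2ccc(OCc3ccccc3)c(OC)c2)[C@@H](C2(c3ccc(OCc4ccccc4)c(OC)c3)SCCCS2)[C@H](O[C@@H]2C[C@H](C)CC[C@H]2C(C)C)O1 | intermediate
13 | potassium (2S,3R)-2-[4-(benzyloxy)-3-methoxybenzyl]-3-{2-[4-(benzyloxy)-3-methoxyphenyl]-1,3-dithian-2-yl}-2-hydroxy-4-oxobutanoate (not isolated) | COc1cc(C[C@@](O)(C(=O)[O-])[C@H](C=O)C2(c3ccc(OCc4ccccc4)c(OC)c3)SCCCS2)ccc1OCc1ccccc1.[K+] | intermediate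
14 | potassium (2S,3S)-2-[4-(benzyloxy)-3-methoxybenzyl]-3-{2-[4-(benzyloxy)-3-methoxyphenyl]-1,3-dithian-2-yl}-2,4-dihydroxybutanoate (not isolated) | COc1cc(C[C@@](O)(C(=O)[O-])[C@H](CO)C2(c3ccc(OCc4ccccc4)c(OC)c3)SCCCS2)ccc1OCc1ccccc1.[K+] | intermediate
15 | (3S,4S)-3-[4-(benzyloxy)-3-methoxybenzyl]-4-{2-[4-(benzyloxy)-3-methoxyphenyl]-1,3-dithian-2-yl}-3-hydroxydihydrofuran-2(3H)-one | COc1cc(C[C@@]2(O)C(=O)OC[C@@H]2C5(c3ccc(OCc4ccccc4)c(OC)c3)SCCCS5)ccc1OCc1ccccc1 | intermediate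
16 | (3S,4S)-4-[4-(benzyloxy)-3-methoxybenzoyl]-3-[4-(benzyloxy)-3-methoxybenzyl]-3-hydroxydihydrofuran-2(3H)-one | COc1cc(C[C@@]2(O)C(=O)OC[C@@H]2C(=O)c2ccc(OCc3ccccc3)c(OC)c2)ccc1OCc1ccccc1 | intermediate
17 | (3S,4S)-3-hydroxy-4-(4-hydroxy-3-methoxybenzoyl)-3-(4-hydroxy-3-methoxybenzyl)dihydrofuran-2(3H)-one | COc1cc(C[C@@]2(O)C(=O)OC[C@@H]2C(=O)c2ccc(O)c(OC)c2)ccc1O | target

**Totals**
Total steps: 9. Longest linear sequence: 7 (steps 1, 4, 5, 6, 7, 8, 9).

**Three steps most likely to fail**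

Step 6 (dianion benzylation). The risks are O-alkylation and poor conversion at the hindered C3. The fallback sets out from 10. The hydroxyl is protected with MOMCl and iPr2NEt in CH2Cl2 to give (3R,4R,5R)-4-{2-[4-(benzyloxy)-3-methoxyphenyl]-1,3-dithian-2-yl}-3-(methoxymethoxy)-5-(l-menthyloxy)dihydrofuran-2(3H)-one F1. Its chelated mono-enolate (LiN(iPr)2 1.2 equiv, THF/DMPU, −78 °C) is alkylated with 4, again anti to the dithiane, to give (3S,4R,5R)-3-[4-(benzyloxy)-3-methoxybenzyl]-4-{2-[4-(benzyloxy)-3-methoxyphenyl]-1,3-dithian-2-yl}-3-(methoxymethoxy)-5-(l-menthyloxy)dihydrofuran-2(3H)-one F2. The MOM ether is then cleaved with CF3CO2H/H2O in CH2Cl2 at 0 °C, which the pseudo-ester acetal, dithiane and benzyl ethers should survive, and the route is rejoined at 12.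

Step 7 (reductive removal of the auxiliary). The risk is that the β-hydroxy aldehyde 13 undergoes retro-aldol cleavage or C3 epimerisation in base before it is reduced. The fallback sets out from 8 and removes the auxiliary before the tertiary alcohol exists. NaBH4/KOH then HCl on 8 gives (4R)-4-{2-[4-(benzyloxy)-3-methoxyphenyl]-1,3-dithian-2-yl}dihydrofuran-2(3H)-one F3. Enolate hydroxylation (KN(SiMe3)2, then the same oxaziridine) gives (3R,4S)-4-{2-[4-(benzyloxy)-3-methoxyphenyl]-1,3-dithian-2-yl}-3-hydroxydihydrofuran-2(3H)-one F4. Dianion benzylation of F4 with 4 (LiN(iPr)2 2.3 equiv, DMPU), anti to the dithiane, rejoins the route at 15. This fallback carries its own risk: the only stereocentre of F3 is α to a transient aldehyde, so its enantiomeric purity must be checked.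

Step 8 (dithiane hydrolysis). The risk is sluggish hydrolysis of a hindered dithiane, with damage to the β-hydroxy ketone on prolonged exposure. The fallback sets out from 15. One sulfur is oxidised with NaIO4 (MeOH/THF/H2O, 0 °C) to (3S,4S)-3-[4-(benzyloxy)-3-methoxybenzyl]-4-{2-[4-(benzyloxy)-3-methoxyphenyl]-1-oxido-1,3-dithian-2-yl}-3-hydroxydihydrofuran-2(3H)-one F5, a mixture of sulfoxide diastereomers. The much more labile monosulfoxide is then hydrolysed with dilute HCl in THF at rt, and the route is rejoined at 16.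

**Further compounds**

F1 | step 6 | (3R,4R,5R)-4-{2-[4-(benzyloxy)-3-methoxyphenyl]-1,3-dithian-2-yl}-3-(methoxymethoxy)-5-(l-menthyloxy)dihydrofuran-2(3H)-one | O=C1[C@H](OCOC)[C@@H](C2(c3ccc(OCc4ccccc4)c(OC)c3)SCCCS2)[C@H](O[C@@H]2C[C@H](C)CC[C@H]2C(C)C)O1
F2 | step 6 | (3S,4R,5R)-3-[4-(benzyloxy)-3-methoxybenzyl]-4-{2-[4-(benzyloxy)-3-methoxyphenyl]-1,3-dithian-2-yl}-3-(methoxymethoxy)-5-(l-menthyloxy)dihydrofuran-2(3H)-one | O=C1[C@](OCOC)(Cc2ccc(OCc3ccccc3)c(OC)c2)[C@@H](C2(c3ccc(OCc4ccccc4)c(OC)c3)SCCCS2)[C@H](O[C@@H]2C[C@H](C)CC[C@H]2C(C)C)O1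
F3 | step 7 | (4R)-4-{2-[4-(benzyloxy)-3-methoxyphenyl]-1,3-dithian-2-yl}dihydrofuran-2(3H)-one | O=C1C[C@@H](C2(c3ccc(OCc4ccccc4)c(OC)c3)SCCCS2)CO1
F4 | step 7 | (3R,4S)-4-{2-[4-(benzyloxy)-3-methoxyphenyl]-1,3-dithian-2-yl}-3-hydroxydihydrofuran-2(3H)-one | O=C1[C@H](O)[C@@H](C2(c3ccc(OCc4ccccc4)c(OC)c3)SCCCS2)CO1
F5 | step 8 | (3S,4S)-3-[4-(benzyloxy)-3-methoxybenzyl]-4-{2-[4-(benzyloxy)-3-methoxyphenyl]-1-oxido-1,3-dithian-2-yl}-3-hydroxydihydrofuran-2(3H)-one (sulfoxide diastereomers) | COc1cc(C[C@@]2(O)C(=O)OC[C@@H]2C5(c3ccc(OCc4ccccc4)c(OC)c3)SCCCS5=O)ccc1OCc1ccccc1
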